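Ring A (C1 acyl carbon, C2 OH, C3 Cl, C4 OMe, C6 pentyl) carries oxygen on alternate carbons, as a cyclised poly-β-carbonyl chain would, and is therefore opened at its C1–C6 bond. The precursor is an open-chain 4-chloro-3,5,7-trioxododecanoate that is already the ester of the C4 phenol of ring B (benzyl olivetolate). In one operation chain C2 adds to the C7 ketone, water leaves and ring A aromatises, so chlorine arrives at C3 without aromatic halogenation and the crowded depside ester need not be forged late. The chain is built on a dioxinone and released as an acylketene; O-methylation and debenzylation finish the route.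

Key step: step 8

Remark: all β-dicarbonyl compounds are drawn as keto tautomers. The chlorine-bearing sp3 carbon of the non-aromatic intermediates is racemic and enolisable, and the target has no stereocentre.

Step 1
Reactants: 1 methyl 3-oxooctanoate
Product: 2 methyl 2-(2-pentyl-1,3-dioxolan-2-yl)acetate
Conditions: HOCH2CH2OH (3 equiv), pTsOH·H2O (5 mol %), toluene, Dean–Stark, reflux
Reagents that add atoms: ethylene glycol, OCCO
Why: Acid-catalysed ketalisation with azeotropic removal of water is routine for β-keto esters and masks the future chain C7 carbonyl, so that chain C6 is not a 1,3-dicarbonyl methylene during steps 3 and 4.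

Step 2
Reactants: 2 methyl 2-(2-pentyl-1,3-dioxolan-2-yl)acetate
Product: 3 N-methoxy-N-methyl-2-(2-pentyl-1,3-dioxolan-2-yl)acetamide
Conditions: MeNH(OMe)·HCl (1.5 equiv), iPrMgCl (3.0 equiv), THF, −20 to 0 °C
Reagents that add atoms: N,O-dimethylhydroxylamine hydrochloride, CNOC.Cl
Why: Direct aminolysis of the ester by the chloromagnesium amide (Weinreb amide synthesis) runs below 0 °C with a weakly basic nucleophile, so β-elimination of the ketal should not compete.

Step 3
Reactants: 3 N-methoxy-N-methyl-2-(2-pentyl-1,3-dioxolan-2-yl)acetamide; 4 2,2,6-trimethyl-4H-1,3-dioxin-4-one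
Product: 6 2,2-dimethyl-6-[2-oxo-3-(2-pentyl-1,3-dioxolan-2-yl)propyl]-4H-1,3-dioxin-4-one, via lithium dienolate 5 (not isolated)
Conditions: 4 (2.2 equiv), LiN(SiMe3)2 (2.2 equiv), THF, −78 °C; then 3, −78 to −30 °C; aq NH4Cl
Reagents that add atoms: none
Why: This is a Claisen-type γ-acylation of the dioxinone dienolate, in which the chelated tetrahedral adduct of the Weinreb amide persists until the quench, so neither double addition nor protonation of the dienolate by the more acidic product can occur.

Step 4
Reactants: 6 2,2-dimethyl-6-[2-oxo-3-(2-pentyl-1,3-dioxolan-2-yl)propyl]-4H-1,3-dioxin-4-one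
Product: 7 6-[1-chloro-2-oxo-3-(2-pentyl-1,3-dioxolan-2-yl)propyl]-2,2-dimethyl-4H-1,3-dioxin-4-one (racemic)
Conditions: NCS (1.0 equiv), iPr2NEt (10 mol %), CH2Cl2, 0 °C to rt
Reagents that add atoms: N-chlorosuccinimide, O=C1CCC(=O)N1Cl
Why: In this electrophilic α-chlorination of an active methylene, only the CH2 between the ketone and dioxinone C6 (a vinylogous β-keto ester position, chain C4) enolises under catalytic amine while the other α-CH2 adjoins the ketal, and the new stereocentre forms racemic and is erased on aromatisation.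

Step 5
Reactants: 7 6-[1-chloro-2-oxo-3-(2-pentyl-1,3-dioxolan-2-yl)propyl]-2,2-dimethyl-4H-1,3-dioxin-4-one
Product: 8 6-(1-chloro-2,4-dioxononyl)-2,2-dimethyl-4H-1,3-dioxin-4-one (racemic)
Conditions: pTsOH·H2O (20 mol %), acetone–H2O (10:1), 40 °C
Reagents that add atoms: water, O
Why: Acid-catalysed ketal hydrolysis spares the dioxinone, whose acetonide can only exchange degenerately with acetone, and a halide-free acid gives no route for chlorine to move to the newly freed C6 methylene.

Step 6
Reactants: 9 olivetolic acid (2,4-dihydroxy-6-pentylbenzoic acid)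
Product: 10 benzyl 2,4-dihydroxy-6-pentylbenzoate (benzyl olivetolate)
Conditions: BnBr (1.05 equiv), KHCO3 (1.2 equiv), DMF, rt
Reagents that add atoms: benzyl bromide, BrCc1ccccc1
Why: In this SN2 O-alkylation of the carboxylate, hydrogencarbonate ionises only the carboxylic acid and not the phenols, and room temperature avoids decarboxylation of the electron-rich acid.

Step 7
Reactants: 8 6-(1-chloro-2,4-dioxononyl)-2,2-dimethyl-4H-1,3-dioxin-4-one; 10 benzyl 2,4-dihydroxy-6-pentylbenzoate
Product: 12 benzyl 4-[(4-chloro-3,5,7-trioxododecanoyl)oxy]-2-hydroxy-6-pentylbenzoate (racemic), via chloro acylketene 11 (not isolated)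
Conditions: 10 (1.5 equiv), toluene (0.1 M), 110 °C, N2 sweep; concentrate, use without chromatography
Reagents that add atoms: none
Why: Retro-hetero-Diels–Alder loss of acetone gives the acylketene, which the free C4 phenol of ring B captures under neutral conditions, whereas the C2 phenol is hydrogen-bonded to the benzyl ester and crowded, so it stays out.

Step 8
Reactants: 12 benzyl 4-[(4-chloro-3,5,7-trioxododecanoyl)oxy]-2-hydroxy-6-pentylbenzoate
Product: 14 benzyl 4-[(3-chloro-2,4-dihydroxy-6-pentylbenzoyl)oxy]-2-hydroxy-6-pentylbenzoate, via cyclic aldol 13 (not isolated)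
Conditions: Et3N (2 equiv), AcOH (1 equiv), CH2Cl2 (0.02 M), 0 °C to rt; then TFA (5 equiv), rt
Reagents that add atoms: none
Why: The triethylammonium acetate buffer interconverts the enol(ate)s of 12, and the one centred on chain C2 adds to the C7 pentyl ketone to give aldol 13, which loses water and enolises at C3 and C5 (the TFA finish completes the dehydration) to deliver ring A of 14 with its new C1–C6 bond. The closest known reaction type is the biomimetic aldol aromatisation of 3,5,7-trioxoalkanoates made by acylketene capture, which gives 2,4-dihydroxy-6-alkylbenzoates; the chlorine on C4 and an aryloxy in place of an alkoxy group are the only departures. The ring closes in the 6-(enolendo)-exo-trig mode when drawn from the dominant C2=C3 enol (6-(enolexo)-exo-trig from the ester enol), and both modes are allowed. No stereocentre survives, since those of 13 and the chlorinated carbon all become sp2. The step needs C2-to-C7 aldol addition to outrun attack of the C5 enol oxygen or of C6 on the aryl ester carbonyl C1, which would expel the ring B phenol; in its favour, the ketone C7 is a better electrophile than the ester, the buffer keeps enolate and phenoxide concentrations low, no nucleophilic solvent is present, and aromatisation makes the wanted path irreversible. Because chlorine already sits on chain C4, it can only end at ring A C3, between the two oxygens.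

Step 9
Reactants: 14 benzyl 4-[(3-chloro-2,4-dihydroxy-6-pentylbenzoyl)oxy]-2-hydroxy-6-pentylbenzoate
Product: 15 benzyl 4-[(3-chloro-2-hydroxy-4-methoxy-6-pentylbenzoyl)oxy]-2-hydroxy-6-pentylbenzoate
Conditions: MeI (1.1 equiv), K2CO3 (1.1 equiv), acetone, rt
Reagents that add atoms: iodomethane, CI
Why: This Williamson etherification is under acidity control, because the ring A C4 hydroxyl (ortho to Cl, para to the acyl group) is the most acidic and the only phenol not tied up in a hydrogen bond to an ester carbonyl, so about one equivalent of base and MeI should alkylate it alone without touching the depside ester.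

Step 10
Reactants: 15 benzyl 4-[(3-chloro-2-hydroxy-4-methoxy-6-pentylbenzoyl)oxy]-2-hydroxy-6-pentylbenzoate
Product: 16 4-[(3-chloro-2-hydroxy-4-methoxy-6-pentylbenzoyl)oxy]-2-hydroxy-6-pentylbenzoic acid (target)
Conditions: H2 (1 atm), 10% Pd/C, EtOAc, rt, stopped after uptake of one equivalent
Reagents that add atoms: none
Why: Catalytic hydrogenolysis of a benzyl ester in neutral ethyl acetate is much faster than hydrodechlorination of an electron-rich aryl chloride, which needs base or long exposure, and it leaves the depside ester, the methyl ether and the decarboxylation-prone acid untouched.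

Compound list
1 | methyl 3-oxooctanoate | CCCCCC(=O)CC(=O)OC | starting material
2 | methyl 2-(2-pentyl-1,3-dioxolan-2-yl)acetate | CCCCCC1(CC(=O)OC)OCCO1 | intermediate
3 | N-methoxy-N-methyl-2-(2-pentyl-1,3-dioxolan-2-yl)acetamide | CCCCCC1(CC(=O)N(C)OC)OCCO1 | intermediate
4 | 2,2,6-trimethyl-4H-1,3-dioxin-4-one | CC1=CC(=O)OC(C)(C)O1 | starting material
5 | lithium 2,2-dimethyl-6-methylidene-1,3-dioxin-4-olate (lithium dienolate of 4, not isolated) | [Li+].[O-]C1=CC(=C)OC(C)(C)O1 | intermediate
6 | 2,2-dimethyl-6-[2-oxo-3-(2-pentyl-1,3-dioxolan-2-yl)propyl]-4H-1,3-dioxin-4-one | CCCCCC1(CC(=O)CC2=CC(=O)OC(C)(C)O2)OCCO1 | intermediate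
7 | 6-[1-chloro-2-oxo-3-(2-pentyl-1,3-dioxolan-2-yl)propyl]-2,2-dimethyl-4H-1,3-dioxin-4-one (racemic) | CCCCCC1(CC(=O)C(Cl)C2=CC(=O)OC(C)(C)O2)OCCO1 | intermediate
8 | 6-(1-chloro-2,4-dioxononyl)-2,2-dimethyl-4H-1,3-dioxin-4-one (racemic) | CCCCCC(=O)CC(=O)C(Cl)C1=CC(=O)OC(C)(C)O1 | intermediate
9 | olivetolic acid (2,4-dihydroxy-6-pentylbenzoic acid) | CCCCCc1cc(O)cc(O)c1C(=O)O | starting material
10 | benzyl 2,4-dihydroxy-6-pentylbenzoate | CCCCCc1cc(O)cc(O)c1C(=O)OCc1ccccc1 | intermediate
11 | 4-chlorododec-1-ene-1,3,5,7-tetrone (acylketene, racemic, not isolated) | CCCCCC(=O)CC(=O)C(Cl)C(=O)C=C=O | intermediate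
12 | benzyl 4-[(4-chloro-3,5,7-trioxododecanoyl)oxy]-2-hydroxy-6-pentylbenzoate (racemic, enolisable at the chlorinated carbon) | CCCCCC(=O)CC(=O)C(Cl)C(=O)CC(=O)Oc1cc(O)c(C(=O)OCc2ccccc2)c(CCCCC)c1 | intermediate
13 | benzyl 4-[(3-chloro-6-hydroxy-2,4-dioxo-6-pentylcyclohexane-1-carbonyl)oxy]-2-hydroxy-6-pentylbenzoate (mixture of stereoisomers and tautomers, not isolated) | CCCCCC1(O)CC(=O)C(Cl)C(=O)C1C(=O)Oc1cc(O)c(C(=O)OCc2ccccc2)c(CCCCC)c1 | intermediate
14 | benzyl 4-[(3-chloro-2,4-dihydroxy-6-pentylbenzoyl)oxy]-2-hydroxy-6-pentylbenzoate | CCCCCc1cc(OC(=O)c2c(CCCCC)cc(O)c(Cl)c2O)cc(O)c1C(=O)OCc1ccccc1 | intermediate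
15 | benzyl 4-[(3-chloro-2-hydroxy-4-methoxy-6-pentylbenzoyl)oxy]-2-hydroxy-6-pentylbenzoate | CCCCCc1cc(OC(=O)c2c(CCCCC)cc(OC)c(Cl)c2O)cc(O)c1C(=O)OCc1ccccc1 | intermediate
16 | 4-[(3-chloro-2-hydroxy-4-methoxy-6-pentylbenzoyl)oxy]-2-hydroxy-6-pentylbenzoic acid | CCCCCc1cc(OC(=O)c2c(CCCCC)cc(OC)c(Cl)c2O)cc(O)c1C(=O)O | target

Total step count: 10.
Longest linear sequence: 9 steps (steps 1–5 and 7–10, from 1 to 16). Step 6 is the only side branch.

Steps most likely to fail

Step 8. The ring B phenol may be expelled before the carbocycle forms. This can happen by lactonisation of the C5 enol oxygen onto the aryl ester, or by base-induced elimination back to the ketene. Chlorine may also be passed between enolates. The fallback sets out from 8 and comes back at 15. Compound 8 itself is treated with Et3N in CH2Cl2. The same C–C bond then forms while the carboxyl group is still locked in the dioxinone, which has no leaving group to lose. This should give 8-chloro-7-hydroxy-2,2-dimethyl-5-pentyl-4H-1,3-benzodioxin-4-one F1. Its single free phenol is methylated (MeI, K2CO3, acetone) to 8-chloro-7-methoxy-2,2-dimethyl-5-pentyl-4H-1,3-benzodioxin-4-one F2. KOH in aqueous DMSO followed by cold acidification opens the acetonide to 3-chloro-2-hydroxy-4-methoxy-6-pentylbenzoic acid F3. Trifluoroacetic anhydride in toluene converts this acid into 3-chloro-2-hydroxy-4-methoxy-6-pentylbenzoic trifluoroacetic anhydride F4. This acylates the unchelated C4 phenol of 10, the classical depside condensation, to give 15. The regiochemistry of chlorine is still fixed by the chain.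

Step 7. The chain's own enolised 1,3-diketone may capture the ketene internally, through oxygen or through C6, faster than the weakly nucleophilic phenol adds. The fallback sets out from 7 and comes back at 12. The order of unmasking and thermolysis is reversed, so the ketene is generated while C7 is still a ketal and no enolised diketone is present. Heating 7 with 10 in toluene at 110 °C should pass through 4-chloro-6-(2-pentyl-1,3-dioxolan-2-yl)hex-1-ene-1,3,5-trione F5. Capture by 10 should then give benzyl 4-{[4-chloro-3,5-dioxo-6-(2-pentyl-1,3-dioxolan-2-yl)hexanoyl]oxy}-2-hydroxy-6-pentylbenzoate F6. Ketal hydrolysis with pTsOH·H2O in wet acetone then releases 12 immediately before the key step.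

Step 4. Chlorine may attack ring carbon C5 of the dioxinone, or a second chlorination may follow the first. The fallback sets out from 4 and comes back at 7. Chlorine is introduced before the acylation, so its position is fixed by construction. Dienolate 5, from 4 and LiN(SiMe3)2 at −78 °C, is quenched with C2Cl6 to give 6-(chloromethyl)-2,2-dimethyl-4H-1,3-dioxin-4-one F7. This is added to LiN(SiMe3)2 (2 equiv) at −78 °C to form lithium 6-(chloromethylidene)-2,2-dimethyl-1,3-dioxin-4-olate F8. Acylation of that dienolate with Weinreb amide 3 gives 7 directly and replaces steps 3 and 4 at the same step count.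

Further compounds
F1 | step 8 | 8-chloro-7-hydroxy-2,2-dimethyl-5-pentyl-4H-1,3-benzodioxin-4-one | CCCCCc1cc(O)c(Cl)c2OC(C)(C)OC(=O)c12
F2 | step 8 | 8-chloro-7-methoxy-2,2-dimethyl-5-pentyl-4H-1,3-benzodioxin-4-one | CCCCCc1cc(OC)c(Cl)c2OC(C)(C)OC(=O)c12
F3 | step 8 | 3-chloro-2-hydroxy-4-methoxy-6-pentylbenzoic acid | CCCCCc1cc(OC)c(Cl)c(O)c1C(=O)O
F4 | step 8 | 3-chloro-2-hydroxy-4-methoxy-6-pentylbenzoic trifluoroacetic anhydride | CCCCCc1cc(OC)c(Cl)c(O)c1C(=O)OC(=O)C(F)(F)F
F5 | step 7 | 4-chloro-6-(2-pentyl-1,3-dioxolan-2-yl)hex-1-ene-1,3,5-trione (racemic) | CCCCCC1(CC(=O)C(Cl)C(=O)C=C=O)OCCO1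
F6 | step 7 | benzyl 4-{[4-chloro-3,5-dioxo-6-(2-pentyl-1,3-dioxolan-2-yl)hexanoyl]oxy}-2-hydroxy-6-pentylbenzoate (racemic) | CCCCCC1(CC(=O)C(Cl)C(=O)CC(=O)Oc2cc(O)c(C(=O)OCc3ccccc3)c(CCCCC)c2)OCCO1
F7 | step 4 | 6-(chloromethyl)-2,2-dimethyl-4H-1,3-dioxin-4-one | ClCC1=CC(=O)OC(C)(C)O1
F8 | step 4 | lithium 6-(chloromethylidene)-2,2-dimethyl-1,3-dioxin-4-olate (alkene geometry not defined) | [Li+].[O-]C1=CC(=CCl)OC(C)(C)O1
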